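The constant I can read from the epsilon run is the second-order rate constant k of the first addition, and I reckon with the fraction of substrate left, not the fraction made.

| flask | substrate | partner | temperature | remark | time |
|---|---|---|---|---|---|
| epsilon | 25 mM | 55.5 mM | 40 °C | run made earlier |  |
| Wednesday's | 37 mM | 30.0 mM | 40 °C |  | 50 min |
| Sunday's | 37 mM | 150 mM | 40 °C |  | 50 min |
| Friday's | 37 mM | 55.5 mM | 40 °C |  | 50 min |
| Saturday's | 37 mM | 40.0 mM | 40 °C |  | 50 min |
| Thursday's | 37 mM | 15.0 mM | 40 °C |  | 50 min |
| Tuesday's | 37 mM | 200 mM | 40 °C |  | 50 min |

- epsilon (time / min: mono adduct / %): 1.33: 10.6; 3.00: 17.1; 6.00: 31.3; 10.0: 42.6; 12.0: 47.8; 20.0: 59.6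

(readings scatter by 1 percentage point)



1. ranking by amount of mono adduct, in percent of the substrate charged, from high to low, at 50 min (Wednesday's / Sunday's / Friday's / Saturday's / Thursday's / Tuesday's)
2. the same order at 2.5 min (Wednesday's / Sunday's / Friday's / Saturday's / Thursday's / Tuesday's)
3. the amount of mono adduct, in percent of the substrate charged of the flask you put first, at 50 min
4. the amount of mono adduct, in percent of the substrate charged of the flask you put last, at 50 min

Counting the mono adduct at 6.00 min as all the substrate turned over, the integrated rate law gives k = 1.22 /M/min, a reading that carries the scatter. The same reckoning at 20.0 min gives 0.973 /M/min, lower, and I read that as mono adduct reacting further.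

Two times matter. The first is the substrate lifetime τ, the reciprocal of k times c(partner) as charged, a pseudo-first-order lifetime, 14.8 min for Friday's. While partner stays near its charge, the fraction of substrate left is exp(−t/τ). The second is the reading time. I suppose that the loss of mono adduct also needs partner, so its lifetime scales with τ, and the flasks differ in the ratio of reading time to τ.

At 50 min that ratio is 3.39 for Friday's, 12.2 for Tuesday's and 0.916 for Thursday's, whose partner covers 40.5% of the substrate as limiting reagent. I put Friday's first. At 2.5 min I put Tuesday's first: with τ = 4.09 min, I expect 45.7% of its substrate turned over.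

The forecast gives Friday's > Saturday's > Wednesday's > Sunday's > Thursday's > Tuesday's at 50 min, with 66% and 20%, and Tuesday's > Sunday's > Friday's > Saturday's > Wednesday's > Thursday's at 2.5 min, where “mono simply follows partner concentration”.

At 50 min the flasks give Friday's > Saturday's > Wednesday's > Sunday's > Tuesday's > Thursday's, with 71.8% and 31.4%, and at 2.5 min they give Tuesday's > Sunday's > Friday's > Saturday's > Wednesday's > Thursday's.

    substrate + partner → mono adduct (k = 1.20 /M/min, Ea = 67.0 kJ/mol)
    partner + mono adduct → bis adduct (k = 0.0380 /M/min, Ea = 67.0 kJ/mol)
    partner + mono adduct → over-reaction product (k = 0.120 /M/min, Ea = 65.0 kJ/mol)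
    partner → decomposed reagent (k = 0.00130 /min, Ea = 100 kJ/mol)
    (constants at 40 °C)

In Friday's flask, with the other concentrations as charged, the half-life of substrate by the first addition alone is 10 min, and that of mono adduct by the over-reaction path alone is ten times as long, 100 min, while my τ of 14.8 min goes 3.39 times into the run. In Tuesday's flask, against my 45.7% of substrate turned over at 2.5 min, the mono adduct stands at 41.8%.

The data were computed from invented constants; noise was put on by code.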